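The coupling partner is what we count in the flask: each addition to the substrate takes one, and tris adduct takes 3.

| setting | dusk | flask |
|---|---|---|
| substrate | 2.5 mM | 5.0 mM |
| coupling partner | 12.5 mM | 12.5 mM |
| remark | run made earlier |  |
| time |  | 6.0 min |

dusk run (percent of the substrate charged)

| time / s | tris adduct / % |
|---|---|
| 10.0 | 19.1 |
| 20.0 | 39.0 |
| 30.0 | 50.9 |
| 40.0 | 58.1 |
| 50.0 | 62.1 |
| 60.0 | 65.7 |
| 80.0 | 69.5 |

(standard deviation of a reading: 0.5 percentage points)

- the numbers in the tables scatter with a standard deviation of 0.5 percentage points
- candidate steps: coupling partner + bis adduct -> tris adduct; substrate -> decomposition product; tris adduct <-> isomer of the product; substrate + coupling partner -> mono adduct; coupling partner + mono adduct -> bis adduct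
- the reaction counts as stopped when no species that holds the substrate changes by six tenths of a point or more over the second half of the time

- which holds at 6.0 min: what has brought the reaction to rest, or that it has not come to rest (forward and back rates have come level / it is still moving / all of the substrate has reacted / the coupling partner has run out first)
- tris adduct at 6.0 min, in percent of the substrate charged

Partner charged per substrate charged is 2.50 in the flask; we call this the additions on offer. The dusk run had 5.00.

First, which numbers must be good? The time need not be: the dusk run gained 3.8 percentage points between its last two readings, and the flask's 6.0 min is far longer than that run's 80.0 s. The scatter of 0.5 points matters little. The charges matter much: by the last dusk reading, on a curve still rising, a whole addition per substrate is worth about 69.5 % of the charge as tris adduct.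

The flask offers fewer additions than tris adduct needs, so the coupling partner is the limiting reagent. We take the last dusk reading, made with partner to spare, as the tris share of finished molecules, and bracket the flask:

all substrate reaches bis adduct first: finished share = 0.500, tris adduct 34.8 %

additions pile onto few molecules: finished share = 0.833, tris adduct 57.9 %

The forecast, narrower than our bracket, says the coupling partner has run out first, with tris adduct at 46 % (40 % to 54 %): “The slow tail fits a tris ⇌ isomer equilibrium”.

    coupling partner + bis adduct → tris adduct (k = 8.10 L mol⁻¹ s⁻¹)
    substrate → decomposition product (k = 5.40 × 10⁻⁴ s⁻¹)
    tris adduct ⇌ isomer of the product (K = 0.390, k = 0.160 s⁻¹)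
    substrate + coupling partner → mono adduct (k = 18.0 L mol⁻¹ s⁻¹)
    coupling partner + mono adduct → bis adduct (k = 54.0 L mol⁻¹ s⁻¹)

The flask gives 42.2 % of tris adduct, and at 6.00 min the coupling partner has run out first, with 0.0068 % of its charge left. Counting additions in the flask then, with mono adduct 1.50 %, bis adduct 36.3 %, and tris adduct plus isomer 58.7 %:

mono + 2 × bis + 3 × (tris + isomer) = 2.50 per substrate

A neighbour flask charged with 31 mM of coupling partner offers 6.20 equiv and uses 3.00 per substrate, keeping 52 % of its partner, and ends with isomer at 28.0 % and tris adduct at 71.9 %.

The runs are simulated for substances that don't exist; noise was put on by code.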